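The readings come from a simulation for substances that don't exist; noise was put on by code.

The flask is charged with less X than Z, and each X turns one Z into G, so X is the limiting reagent. The X ceiling is 50.0%: the share of the Z charged that the charge of X can turn. G and Q together climb towards it.

| flask | Z | X | remark | time |
|---|---|---|---|---|
| eta | 0.050 M | 0.025 M | the very flask that is asked about, followed so far |  |
| epsilon | 0.025 M | 0.025 M | run made earlier |  |
| flask | 0.050 M | 0.0250 M |  | 4.0 min |

| run | time / s | G / % | Q / % |
|---|---|---|---|
| eta | 30.0 | 27 | 0 |
| eta | 40.0 | 28 | 2 |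
| eta | 60.0 | 36 | 4 |
| eta | 80.0 | 38 | 6 |
| eta | 120 | 41 | 8 |
| epsilon | 30.0 | 33 | 1 |
| epsilon | 40.0 | 38 | 2 |
| epsilon | 60.0 | 44 | 4 |
| epsilon | 80.0 | 52 | 5 |
| epsilon | 90.0 | 53 | 6 |

(standard deviation of a reading: 1.5 percentage points)

- time, not beyond 4.0 min, at which the flask holds most G
- the amount of G, in percent of the Z charged, at that time
- the first time at which G reaches 20%, in the same percent, in min

- candidate steps: Z + X -> G + J; Z <-> L; G -> Q

In the epsilon run, charged equally, the turned fraction (G plus Q) over the unturned fraction grows as rate constant times charge times time, so its last reading gives a rate constant of 0.640 M⁻¹ s⁻¹. In the eta run, Q of 8% at 120 s, set against the mid-span G of 36%, gives a leak of G into Q of 0.00185 s⁻¹. For this flask, the second-order law for unequal charges, with Q neglected, puts 20% at 0.300 min.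

G peaks where making equals leaking. Putting G at the ceiling leaves a gap below the ceiling of 5.79%, reached at 1.64 min. That G is the weak link, since the gap and the Q reading of 8% both come off it. Going round again with the lowered G narrows the gap to 3.76%, which moves the peak to 2.05 min with G at 38.2%.

The forecast says 1.9 min, 40.5% and 0.3 min, adding that “the peak is flat”. Its peak is higher than this reckoning's and earlier.

The flask gives 2.08 min, 39.5% and 0.310 min, and the forecast holds within its tolerance.

    Z + X → G + J (k = 0.640 M⁻¹ s⁻¹)
    Z ⇌ L (K = 2.30, k = 9.90 × 10⁻⁴ s⁻¹)
    G → Q (k = 0.00160 s⁻¹)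

The peak lies under the ceiling, and one reason is the shrinking supply of X: with X kept at its charge, the highest G is 73.8% against 39.5%. The forecast's 40.5% stands below that held-X value, so the run with X held is what would make it wrong. A neighbour flask charged with 0.0063 M of X, its Z as in this flask, has a ceiling of 12.6%, and its computed best is 10.5%.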